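## The problem

Target 36 is a 5,10-cis-clerodane, (5S,7S,8S,9R,10R,13R) in clerodane numbering as encoded in its SMILES. Ring A (C1–C5, C10) carries a 2-hydroxy-1-en-3-one (diosphenol) flanked by the exocyclic C4=C18 methylene. Ring B (C5–C10) carries the C7 acetate, the C8 methyl (C17), the quaternary C9 (methyl C20 and the C11–C15 acid chain with methyl C16 on C13) and the fusion methine C10, next to the second quaternary carbon C5 (methyl C19). The C13 centre lies three methylenes from the ring, cannot be induced from it, and is best bought. C5 and C10 can be set together, and C10 can then steer C9, because a reagent at C9 avoids the C10–C1 bond. C7 and C8 lie between two pairs of substituents of almost equal size (C4/C19 on C5, C20/C11 on C9), so substrate control there is weak and a reagent or a directing group must take over. The diosphenol with its cross-conjugated exocyclic enone will not survive strong base, hydride or hydrogenation and must be unveiled last. The secondary acetate beside a free acid forbids a late saponification. Ring A also hides a regiochemical trap: C2 and C3 are nearly equivalent carbonyl carbons, yet the methylene must go to C4 only. The feature that opens the molecule is that C5 is quaternary and cis-fused to C10 while ring A is at the 1,2-dione level: seen from C5, ring B is a 4-methylcyclohexa-2,5-dienone and ring A is a 2,3-dioxobutyl chain whose terminal carbon C1 is bonded to C10.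

## Retrosynthesis

**Unveiling ring A (36 ⇒ 35 ⇒ 32).** The last cuts are the protecting groups and C4=C18. Target 36 is traced to keto-ketal 35, and 35 to ketone 32 by a Mannich/elimination methylenation. Methylenating a free 2,3-dione would give C1 and C4 products, because its dienediolate is ambident. In 32 the C2 carbon is a ketal, so C4 is the only enolisable position. The forward steps ask for ketone enolisation beside an acetate and a tert-butyl ester, and for one acid treatment that frees the dione and the acid together.

**C7 and C8 (32 ⇒ 29 ⇒ 28 ⇒ 27 ⇒ 25 ⇒ 24).** Ketone 32 comes from alcohol 29 by acetylation (30), desilylation (31) and oxidation. In 29 the C8–H bond is cut by a hydroxyl-directed hydrogenation of allylic alcohol 28, and the C7–H bond by a reagent-controlled reduction of enone 27. Enone 27 comes from exocyclic alkene 25 by allylic oxidation, and 25 from ketone 24 by methylenation. Hydroxylating the C7 enolate of 24 would be shorter, but it would leave C7 to the weak substrate bias and require olefination of an α-oxygenated neopentyl ketone. The precursor 24 has lost two stereocentres.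

**The quaternary C9 (24 ⇒ 23 ⇒ 16 + 22; 16 ⇒ 15).** The C9–C11 and C9–C20 bonds are cut back to enone 15. The ring B double bond is kept through both alkylations (16, then 23) because it confines enolisation to C9: C5 has no γ-hydrogen, whereas the saturated ketone would enolise toward C7. Methyl goes in first so that the chain iodide 22 enters second, anti to the C10–C1 bond. The forward reaction must alkylate a tetrasubstituted enolate with an unactivated primary iodide.

**The chain (22 ⇒ 21 ⇒ 19 ⇒ 17).** C13 is taken from half-ester 17. Its acid terminus becomes C11 and its ester terminus C15. The detour through lactone 19 and iodo acid 21 exchanges the methyl ester for a tert-butyl ester, which falls in the final acid step and spares the acetate.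

**Masking ring A (15 ⇒ 14 ⇒ 13 ⇒ 12).** Silyl ether 15 is traced through alcohol 14 and keto-ketal 13 to trione 12. A ketal at C2 is preferred to an enol ether or a diol acetonide because it tells C2 from C3 at the one stage where they differ sterically, and it leaves no acidic hydrogen in ring A. The forward steps ask for regioselective ketalisation and for reduction of a saturated ketone beside an enone.

**The key cut (12 ⇒ 11).** Cutting C1–C10 turns bicyclic 12 into the achiral monocyclic dienone 11. Cuts at C9–C10 or C5–C10 would leave C5 or C9 to be made on an acyclic chain. This cut makes ring A and both fusion stereocentres in one catalytic step, with the dione already in place. The forward reaction must choose between two enantiotopic enone arms.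

**The dienone (11 ⇒ 10 ⇒ 9 ⇒ 8 ⇒ 5 + 6; 5 ⇒ 1 + 2).** The dione of 11 is made last, from diol 10, so that the cyclisation cannot start without the catalyst. Diol 10 comes from the crotyl dienone 9, and 9 from enone 8 by dehydrogenation. Enone 8 is the Robinson product of aldehyde 5 and methyl vinyl ketone 6, and 5 is the Claisen product of propanal 1 and but-3-en-2-ol 2.

## Roads not taken

**Alternative 1:** The cuts are C5–C19 and C4–C18 of the protected decalinone A1, leading back to the Δ4-octalone A2. In the forward step Me2CuLi adds to C5 of A2 and the C3 enolate is trapped at C4 by dimethylmethyleneiminium iodide, followed by elimination.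
- Merits: the enolate is born regiospecifically at C4, so the C1/C4 problem never arises. The chosen plan pays for the same certainty by carrying a C2 ketal through seventeen steps; here Alternative 1 is better.
- Weak points: the cuprate must create a quaternary carbon next to C10, which already carries the quaternary C9, and the cis fusion rests on substrate control. A1 lacks the C2 oxygen, which would have to be introduced beside the α-methylene ketone. A2 still contains C7, C8, C9 and C10, so the ring B problem is only moved.
- Comparison: the chosen plan sets C5 and C10 by catalyst control six steps from commodity chemicals and delivers ring A at the dione level.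

**Alternative 2:** The cuts are C5–C10 and C8–C9 of the octalin A3, leading back to the acyclic trienone A4. In the forward step a chiral oxazaborolidinium acid promotes an intramolecular Diels–Alder reaction.
- Merits: both rings and four stereocentres, including both quaternary carbons, form in one catalytic step. The chosen plan needs its key step, two alkylations and five further steps for the same centres; in convergence Alternative 2 is clearly better.
- Weak points: the diene terminus C5 is fully substituted with a methyl group on the inside, and the dienophile is trisubstituted, so two bonds to quaternary carbons must form at once. The endo/exo preference decides the ring fusion. A3 has its ring A carbonyl at C1 and nothing at C2–C4, and its C11 ester must still be homologated to the chain with C13.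
- Comparison: the chosen plan has a key step with close precedent, ring A at the right oxidation level, and the chain attached intact.

**Alternative 3:** The cut is C9–C10 of the decalin A5, leading back to the dienone A6 with a tethered 1,1-disubstituted alkene. In the forward step Fe(acac)3 and PhSiH3 generate the tertiary C9 radical, which adds 6-exo to the dienone.
- Merits: radical conjugate addition is well suited to the congested C9–C10 bond, the weakest point of the chosen plan (step 14). The chain, C7 and C8 are assembled beforehand on an open chain.
- Weak points: the two enone arms of A6 are diastereotopic, so C5, C9 and C10 depend on remote induction from C7 and C8 through a planar radical. Ring A of A5 is a 2-ketone with a Δ3 alkene; it lacks the C3 oxygen and C18, and C4 is a β-carbon that cannot be methylenated directly.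
- Comparison: the chosen plan has catalyst-controlled absolute configuration and a ring A that needs no further oxidation.

Key step: step 6

Remarks on the chemistry:
- Bicyclic compounds are named with clerodane numbering (C17 on C8, C18 on C4, C19 on C5, C20 on C9, chain C11–C15 with C16 on C13).
- 2,3-Diones such as 12 are drawn as diketones but are expected to exist largely as enols.
- The quinine-derived thiourea is assumed to select the enone arm that gives (4aS,8aR)-12; if the sense is opposite, the quinidine-derived pseudo-enantiomer is used with no other change.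
- C3 in 14–31 and C9 in 16 are drawn as the expected major epimers, and C7 in 26 and C4 in 33 and 34 without configuration; all these centres are erased or overwritten later.

## Route

Step 1
Reactants: 1 propanal; 2 but-3-en-2-ol
Product: 5 (E)-2-methylhex-4-enal (racemic), via acetal 3 (not isolated), via allyl propenyl ether 4 (not isolated)
Conditions: TsOH·H2O (cat.), mesitylene, 150 °C, removal of water
Reagents that add atoms: none
Why: Acetal formation and loss of one alcohol give the allyl propenyl ether, whose Claisen rearrangement through a chair with the methyl group equatorial should give the (E)-alkene; the α-centre is racemic and is erased in step 3.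

Step 2
Reactants: 5 (E)-2-methylhex-4-enal; 6 methyl vinyl ketone
Product: 8 4-[(E)-but-2-en-1-yl]-4-methylcyclohex-2-en-1-one (racemic), via keto aldehyde 7 (not isolated)
Conditions: H2SO4 (cat.), toluene, 45 °C then reflux, water separator
Reagents that add atoms: none
Why: Acid-catalysed Michael addition of the aldehyde enol and intramolecular aldol condensation (Robinson annulation) are established for α-branched aldehydes and create the quaternary carbon that becomes C5.

Step 3
Reactants: 8 4-[(E)-but-2-en-1-yl]-4-methylcyclohex-2-en-1-one
Product: 9 4-[(E)-but-2-en-1-yl]-4-methylcyclohexa-2,5-dien-1-one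
Conditions: DDQ, 1,4-dioxane, reflux
Reagents that add atoms: none
Why: Quinone dehydrogenation of 4,4-disubstituted cyclohexenones gives cross-conjugated dienones; the quaternary carbon becomes non-stereogenic, so the material is now achiral.

Step 4
Reactants: 9 4-[(E)-but-2-en-1-yl]-4-methylcyclohexa-2,5-dien-1-one
Product: 10 4-(2,3-dihydroxybutyl)-4-methylcyclohexa-2,5-dien-1-one (racemic threo diol)
Conditions: OsO4 (cat.), N-methylmorpholine N-oxide, acetone–H2O, 0 °C to rt
Reagents that add atoms: osmium tetroxide, O=[Os](=O)(=O)=O (both oxygens, regenerated by N-methylmorpholine N-oxide, C[N+]1([O-])CCOCC1)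
Why: Catalytic syn-dihydroxylation is electrophilic and should take the isolated disubstituted alkene in preference to the two electron-poor dienone double bonds; the diol configuration is irrelevant.

Step 5
Reactants: 10 4-(2,3-dihydroxybutyl)-4-methylcyclohexa-2,5-dien-1-one
Product: 11 4-methyl-4-(2,3-dioxobutyl)cyclohexa-2,5-dien-1-one
Conditions: IBX (2-iodoxybenzoic acid), DMSO, rt
Reagents that add atoms: none
Why: IBX oxidises secondary 1,2-diols to 1,2-diketones without C–C cleavage and without base, which keeps the enolisable dione from cyclising before the chiral catalyst is present.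

Step 6
Reactants: 11 4-methyl-4-(2,3-dioxobutyl)cyclohexa-2,5-dien-1-one
Product: 12 (4aS,8aR)-8a-methyl-1,4,4a,8a-tetrahydronaphthalene-2,3,6(5H)-trione (clerodane 2,3,8-trione with a C6=C7 alkene; H-10 cis to C19)
Conditions: N-[3,5-bis(trifluoromethyl)phenyl]-N′-[(8α,9S)-6′-methoxycinchonan-9-yl]thiourea (10 mol %), toluene, rt
Reagents that add atoms: none
Why: The quinuclidine nitrogen removes a proton from the terminal methyl group (C1) of the α-diketone and holds the enolate as an ion pair while the thiourea hydrogen-bonds to the dienone carbonyl; C1 then adds to C10 of one enone arm and the ring B dienolate is protonated at C9. The closest known reaction type is the amine–thiourea-catalysed desymmetrisation of 4,4-disubstituted cyclohexadienones by intramolecular Michael addition of tethered carbon acids, together with the use of 1,2-diketones as Michael donors under such catalysts. Ring A closes in the 6-exo-trig mode. C5 becomes stereogenic only through the choice between the two enantiotopic arms, which the catalyst makes. C10 is fixed by the tether: the nucleophile hangs from C5 and reaches C10 only on its own face, so H-10 is cis to the C5 methyl. The step needs enantiotopic-group selectivity (catalyst), carbon over oxygen attack (oxa-Michael adducts of the enol oxygen revert, the C–C adduct does not) and enolisation toward C1 (the C4 enolate cannot close a strain-free ring and enolisation is reversible).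

Step 7
Reactants: 12 bicyclic trione
Product: 13 2,2-ethylenedioxy-3,8-dione (C2 dioxolane of 12)
Conditions: HOCH2CH2OH, TsOH·H2O (cat.), benzene, reflux, water separator
Reagents that add atoms: ethane-1,2-diol, OCCO
Why: The α-dicarbonyl unit is far more electrophilic than the conjugated enone. A C3 ketal would put one oxygen 1,3-diaxial to a carbon substituent of the quaternary C5 in either chair, whereas the C2 ketal can turn its axial oxygen toward H-10, so equilibrating ketalisation should stop at C2.

Step 8
Reactants: 13 keto-ketal
Product: 14 3-hydroxy-2,2-ethylenedioxy-6-en-8-one (hydroxyl trans to C19)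
Conditions: NaBH4, MeOH–CH2Cl2, −78 °C
Reagents that add atoms: none
Why: Borohydride reduces a saturated, inductively activated ketone faster than a conjugated enone at low temperature, as in selective reductions of ene-diones. Hydride should come from the convex face; the C3 configuration is of no consequence.

Step 9
Reactants: 14 hydroxy ketal
Product: 15 3-(tert-butyldimethylsilyloxy)-2,2-ethylenedioxy-6-en-8-one
Conditions: tBuMe2SiOTf, 2,6-lutidine, CH2Cl2, −78 to 0 °C
Reagents that add atoms: tert-butyldimethylsilyl triflate, CC(C)(C)[Si](C)(C)OS(=O)(=O)C(F)(F)F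
Why: Silyl triflate with a hindered pyridine base silylates hindered secondary alcohols; ring A is now free of carbonyl groups and acidic hydrogens.

Step 10
Reactants: 15 silyl ether enone
Product: 16 9-methyl enone (methyl cis to H-10 expected; the epimer serves equally)
Conditions: LiN(iPr)2, THF, −78 °C; MeI, −78 to −20 °C
Reagents that add atoms: iodomethane, CI
Why: Kinetic α′-deprotonation of the enone can occur only at C9 (C5 carries no γ-hydrogen), and the enolate is methylated; the new C9 centre is planarised again in step 14.

Step 11
Reactants: 17 methyl hydrogen (R)-3-methylglutarate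
Product: 19 (R)-4-methyltetrahydro-2H-pyran-2-one, via hydroxy ester 18 (not isolated)
Conditions: BH3·SMe2, THF, 0 °C to rt; then TsOH·H2O (cat.), toluene, 60 °C
Reagents that add atoms: none
Why: Borane reduces the free carboxylic acid much faster than the ester, and the hydroxy ester lactonises under acid; the stereocentre is not touched.

Step 12
Reactants: 19 (R)-4-methyltetrahydro-2H-pyran-2-one
Product: 21 (S)-5-iodo-3-methylpentanoic acid, via silyl ester 20 (not isolated)
Conditions: Me3SiI, CH2Cl2, rt to 40 °C; then H2O
Reagents that add atoms: iodotrimethylsilane, C[Si](C)(C)I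
Why: Silylation of the lactone carbonyl and SN2 attack of iodide at the O–CH2 carbon is the known cleavage of lactones to ω-iodo acids; the descriptor changes only through priorities.

Step 13
Reactants: 21 (S)-5-iodo-3-methylpentanoic acid
Product: 22 tert-butyl (S)-5-iodo-3-methylpentanoate
Conditions: tert-butyl 2,2,2-trichloroacetimidate, BF3·OEt2 (cat.), CH2Cl2–cyclohexane, rt
Reagents that add atoms: tert-butyl 2,2,2-trichloroacetimidate, CC(C)(C)OC(=N)C(Cl)(Cl)Cl
Why: Acid-catalysed imidate esterification needs no base, which would close the iodo acid back to the lactone.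

Step 14
Reactants: 16 9-methyl enone; 22 tert-butyl (S)-5-iodo-3-methylpentanoate
Product: 23 9,9-dialkylated enone (C20 trans and C11 chain cis to H-10)
Conditions: LiN(iPr)2, THF, −78 to 0 °C; then 22, DMPU, −40 °C to rt
Reagents that add atoms: none
Why: The tetrasubstituted α′-enolate is alkylated by the primary iodide in a dipolar cosolvent. The electrophile should enter anti to the C10–C1 bond, on the convex face of the cis-fused bicycle, which places the chain cis to H-10 and is the reason for introducing methyl first.

Step 15
Reactants: 23 dialkylated enone
Product: 24 saturated C8 ketone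
Conditions: H2 (1 atm), Pd/C, EtOAc, rt
Reagents that add atoms: none
Why: Catalytic hydrogenation removes the enone double bond once it has served to direct enolisation; no stereocentre is formed.

Step 16
Reactants: 24 saturated C8 ketone
Product: 25 8(17)-methylene compound
Conditions: Ph3PCH3Br, KOtBu, toluene, 90 °C
Reagents that add atoms: methyltriphenylphosphonium bromide, C[P+](c1ccccc1)(c1ccccc1)c1ccccc1.[Br-]
Why: Wittig methylenation with excess salt-free ylide at elevated temperature is the standard answer to ketones flanked by a quaternary carbon; neither α-carbon can epimerise.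

Step 17
Reactants: 25 8(17)-methylene compound
Product: 27 8(17)-en-7-one, via allylic alcohol 26 (not isolated)
Conditions: SeO2 (cat.), tBuOOH, CH2Cl2, rt; then DMP (1,1,1-triacetoxy-1,1-dihydro-1,2-benziodoxol-3(1H)-one), NaHCO3, CH2Cl2, rt
Reagents that add atoms: tert-butyl hydroperoxide, CC(C)(C)OO (oxygen delivered through selenium dioxide, O=[Se]=O)
Why: The ene/[2,3]-sigmatropic allylic oxidation can only reach C7, the single allylic CH2, and periodinane oxidation converges both carbinol epimers and any enone already formed.

Step 18
Reactants: 27 8(17)-en-7-one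
Product: 28 allylic alcohol (7-hydroxyl cis to H-10 and C19)
Conditions: (R)-2-methyl-CBS-oxazaborolidine [(3aR)-1-methyl-3,3-diphenyltetrahydro-1H,3H-pyrrolo[1,2-c][1,3,2]oxazaborole] (0.5 equiv), catecholborane, toluene, −78 °C
Reagents that add atoms: none
Why: In the CBS reduction of enones the alkenyl carbon (C8) takes the role of the large group and the C6 methylene that of the small one, so the (R)-catalyst should deliver hydride to the face that leaves the hydroxyl cis to H-10; catecholborane at low temperature does not hydroborate the alkene. Reagent control is used because the substrate bias at C7 is weak.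

Step 19
Reactants: 28 allylic alcohol
Product: 29 7-hydroxy-8-methyl compound (C17 cis to C20 and trans to the hydroxyl)
Conditions: [Ir(cod)(PCy3)(py)]PF6 (5 mol %), H2 (1 atm), CH2Cl2, rt
Reagents that add atoms: none
Why: In hydroxyl-directed hydrogenation the cationic iridium centre binds the C7 hydroxyl and delivers hydrogen to C8 on that face, so C17 ends up trans to the oxygen, as known for 2-methylenecyclohexanols.

Step 20
Reactants: 29 7-hydroxy-8-methyl compound
Product: 30 7-acetate
Conditions: Ac2O, DMAP (cat.), pyridine, CH2Cl2, rt
Reagents that add atoms: acetic anhydride, CC(=O)OC(C)=O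
Why: Nucleophile-catalysed acylation of the only free hydroxyl; the acetate also protects C7 during the oxidation at C3.

Step 21
Reactants: 30 7-acetate
Product: 31 3-alcohol
Conditions: Bu4NF, AcOH, THF, rt to 45 °C
Reagents that add atoms: none
Why: Fluoride cleaves the silyl ether; buffering with acetic acid keeps the medium from attacking the acetate.

Step 22
Reactants: 31 3-alcohol
Product: 32 3-ketone with C2 dioxolane
Conditions: DMP, NaHCO3, CH2Cl2, rt
Reagents that add atoms: none
Why: Buffered periodinane oxidation of a secondary alcohol is neutral enough for the ketal, the acetate and the tert-butyl ester.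

Step 23
Reactants: 32 3-ketone with C2 dioxolane
Product: 35 4(18)-methylene 3-ketone with C2 dioxolane, via Mannich base 33 (not isolated), via ammonium iodide 34 (not isolated)
Conditions: LiN(SiMe3)2, THF, −78 °C; CH2=NMe2+ I−, −78 to 0 °C; MeI, CH2Cl2, rt; aq. NaHCO3
Reagents that add atoms: dimethylmethyleneiminium iodide, C=[N+](C)C.[I-]
Why: The ketone can enolise only toward C4 because C2 is a ketal carbon, and one equivalent of amide base takes the ketone before the esters. Mannich reaction with the iminium salt, N-methylation and base-induced elimination is the standard α-methylenation sequence.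

Step 24
Reactants: 35 4(18)-methylene 3-ketone with C2 dioxolane
Product: 36 CNP0257844.1
Conditions: CF3CO2H–H2O (9:1), 0 °C to rt
Reagents that add atoms: water, O
Why: Aqueous acid hydrolyses the dioxolane and cleaves the tert-butyl ester with loss of isobutene. The liberated 2,3-dione can enolise only toward C1 and so gives the diosphenol, while the acetate and the exocyclic alkene (which has no position to migrate to) are expected to survive.

## Compound list

1 | propanal | CCC=O | starting material
2 | but-3-en-2-ol (racemic) | CC(O)C=C | starting material
3 | 1,1-bis(but-3-en-2-yloxy)propane | CCC(OC(C)C=C)OC(C)C=C | intermediate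
4 | 3-(prop-1-en-1-yloxy)but-1-ene | CC=COC(C)C=C | intermediate
5 | (E)-2-methylhex-4-enal (racemic) | C/C=C/CC(C)C=O | intermediate
6 | methyl vinyl ketone | CC(=O)C=C | starting material
7 | (E)-2-methyl-2-(3-oxobutyl)hex-4-enal (racemic) | C/C=C/CC(C)(C=O)CCC(C)=O | intermediate
8 | 4-[(E)-but-2-en-1-yl]-4-methylcyclohex-2-en-1-one (racemic) | C/C=C/CC1(C)CCC(=O)C=C1 | intermediate
9 | 4-[(E)-but-2-en-1-yl]-4-methylcyclohexa-2,5-dien-1-one | C/C=C/CC1(C)C=CC(=O)C=C1 | intermediate
10 | 4-(2,3-dihydroxybutyl)-4-methylcyclohexa-2,5-dien-1-one (racemic threo diol, one enantiomer drawn) | C[C@@H](O)[C@H](O)CC1(C)C=CC(=O)C=C1 | intermediate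
11 | 4-methyl-4-(2,3-dioxobutyl)cyclohexa-2,5-dien-1-one | CC(=O)C(=O)CC1(C)C=CC(=O)C=C1 | intermediate
12 | (4aS,8aR)-8a-methyl-1,4,4a,8a-tetrahydronaphthalene-2,3,6(5H)-trione (cis-fused; H-10 cis to C19) | C1C(=O)C(=O)C[C@@H]2CC(=O)C=C[C@]12C | intermediate
13 | C2 ethylene ketal of 12 (2,2-ethylenedioxy-3,8-dione with C6=C7 alkene) | C1C(=O)C2(OCCO2)C[C@@H]3CC(=O)C=C[C@]13C | intermediate
14 | 3-hydroxy-2,2-ethylenedioxy-6-en-8-one (3-OH trans to C19) | C1[C@H](O)C2(OCCO2)C[C@@H]3CC(=O)C=C[C@]13C | intermediate
15 | 3-(tert-butyldimethylsilyloxy)-2,2-ethylenedioxy-6-en-8-one | C1[C@H](O[Si](C)(C)C(C)(C)C)C2(OCCO2)C[C@@H]3CC(=O)C=C[C@]13C | intermediate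
16 | 9-methyl derivative of 15 (methyl cis to H-10, expected major epimer) | C1[C@H](O[Si](C)(C)C(C)(C)C)C2(OCCO2)C[C@@H]3[C@@H](C)C(=O)C=C[C@]13C | intermediate
17 | methyl hydrogen (R)-3-methylglutarate | OC(=O)C[C@@H](C)CC(=O)OC | starting material
18 | methyl (R)-5-hydroxy-3-methylpentanoate | OCC[C@@H](C)CC(=O)OC | intermediate
19 | (R)-4-methyltetrahydro-2H-pyran-2-one | O1CC[C@@H](C)CC1=O | intermediate
20 | trimethylsilyl (S)-5-iodo-3-methylpentanoate | ICC[C@@H](C)CC(=O)O[Si](C)(C)C | intermediate
21 | (S)-5-iodo-3-methylpentanoic acid | ICC[C@@H](C)CC(=O)O | intermediate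
22 | tert-butyl (S)-5-iodo-3-methylpentanoate | ICC[C@@H](C)CC(=O)OC(C)(C)C | intermediate
23 | 9-methyl-9-[(3R)-5-tert-butoxy-3-methyl-5-oxopentyl] enone (C20 trans, chain cis to H-10; 3-OTBS, C2 dioxolane, C6=C7 alkene, 8-one) | C1[C@H](O[Si](C)(C)C(C)(C)C)C2(OCCO2)C[C@@H]3[C@@](C)(CC[C@@H](C)CC(=O)OC(C)(C)C)C(=O)C=C[C@]13C | intermediate
24 | 6,7-dihydro derivative of 23 (saturated 8-ketone) | C1[C@H](O[Si](C)(C)C(C)(C)C)C2(OCCO2)C[C@@H]3[C@@](C)(CC[C@@H](C)CC(=O)OC(C)(C)C)C(=O)CC[C@]13C | intermediate
25 | 8(17)-methylene compound | C1[C@H](O[Si](C)(C)C(C)(C)C)C2(OCCO2)C[C@@H]3[C@@](C)(CC[C@@H](C)CC(=O)OC(C)(C)C)C(=C)CC[C@]13C | intermediate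
26 | 7-hydroxy-8(17)-methylene compound (C7 epimers) | C1[C@H](O[Si](C)(C)C(C)(C)C)C2(OCCO2)C[C@@H]3[C@@](C)(CC[C@@H](C)CC(=O)OC(C)(C)C)C(=C)C(O)C[C@]13C | intermediate
27 | 8(17)-en-7-one | C1[C@H](O[Si](C)(C)C(C)(C)C)C2(OCCO2)C[C@@H]3[C@@](C)(CC[C@@H](C)CC(=O)OC(C)(C)C)C(=C)C(=O)C[C@]13C | intermediate
28 | 7-hydroxy-8(17)-methylene compound (7-OH cis to H-10 and C19) | C1[C@H](O[Si](C)(C)C(C)(C)C)C2(OCCO2)C[C@@H]3[C@@](C)(CC[C@@H](C)CC(=O)OC(C)(C)C)C(=C)[C@@H](O)C[C@]13C | intermediate
29 | 7-hydroxy-8-methyl compound (C17 cis to C20, trans to 7-OH) | C1[C@H](O[Si](C)(C)C(C)(C)C)C2(OCCO2)C[C@@H]3[C@@](C)(CC[C@@H](C)CC(=O)OC(C)(C)C)[C@H](C)[C@@H](O)C[C@]13C | intermediate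
30 | 7-acetate of 29 | C1[C@H](O[Si](C)(C)C(C)(C)C)C2(OCCO2)C[C@@H]3[C@@](C)(CC[C@@H](C)CC(=O)OC(C)(C)C)[C@H](C)[C@@H](OC(C)=O)C[C@]13C | intermediate
31 | 3-alcohol (7-acetate, C2 dioxolane, tert-butyl ester) | C1[C@H](O)C2(OCCO2)C[C@@H]3[C@@](C)(CC[C@@H](C)CC(=O)OC(C)(C)C)[C@H](C)[C@@H](OC(C)=O)C[C@]13C | intermediate
32 | 3-ketone (7-acetate, C2 dioxolane, tert-butyl ester) | C1C(=O)C2(OCCO2)C[C@@H]3[C@@](C)(CC[C@@H](C)CC(=O)OC(C)(C)C)[C@H](C)[C@@H](OC(C)=O)C[C@]13C | intermediate
33 | 4-(dimethylaminomethyl) derivative of 32 (C4 epimers) | CN(C)CC1C(=O)C2(OCCO2)C[C@@H]3[C@@](C)(CC[C@@H](C)CC(=O)OC(C)(C)C)[C@H](C)[C@@H](OC(C)=O)C[C@]13C | intermediate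
34 | 4-(trimethylammoniomethyl) iodide derived from 33 | C[N+](C)(C)CC1C(=O)C2(OCCO2)C[C@@H]3[C@@](C)(CC[C@@H](C)CC(=O)OC(C)(C)C)[C@H](C)[C@@H](OC(C)=O)C[C@]13C.[I-] | intermediate
35 | 4(18)-methylene 3-ketone (7-acetate, C2 dioxolane, tert-butyl ester) | C=C1C(=O)C2(OCCO2)C[C@@H]3[C@@](C)(CC[C@@H](C)CC(=O)OC(C)(C)C)[C@H](C)[C@@H](OC(C)=O)C[C@]13C | intermediate
36 | CNP0257844.1, (5S,7S,8S,9R,10R,13R)-7-acetoxy-2-hydroxy-3-oxo-5,10-cis-cleroda-1,4(18)-dien-15-oic acid | C=C1C(=O)C(O)=C[C@@H]2[C@@](C)(CC[C@@H](C)CC(=O)O)[C@H](C)[C@@H](OC(C)=O)C[C@]12C | target

## Step count and risks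

Total step count: 24. Longest linear sequence: 21 (steps 1–10 and 14–24); the chain fragment takes steps 11–13.

**Step 6 (key step).** The methyl group of an open-chain 1,2-diketone is a weaker carbon acid than the donors usually used in such desymmetrisations. Catalysed enolisation may be slow, so an uncatalysed racemic cyclisation or reversible trapping of the enol oxygen by the dienone could erode the enantiomeric excess. The fallback changes the mode of activation from general-base to enamine catalysis: setting out from 11, 9-amino(9-deoxy)epi-quinidine or 9-amino(9-deoxy)epi-quinine (whichever pseudo-enantiomer is appropriate for 12) with an acid co-catalyst condenses at the more accessible C2 carbonyl, and the resulting secondary enamine is nucleophilic at C1. Hydrolysis returns to the route at 12, and no compound outside the list is isolated.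

**Step 14.** Substitution at a tetrasubstituted enolate carbon by an unactivated primary iodide may be slow, which leaves room for proton transfer from the ester α-methylene, O-alkylation or elimination of hydrogen iodide. The fallback forms the same bond by an aldol addition and removes the oxygen afterwards. Iodide 22 is oxidised with trimethylamine N-oxide to tert-butyl (R)-3-methyl-5-oxopentanoate F1. The lithium enolate of 16 adds to F1 at −78 °C on the same convex face to give the 11-hydroxy aldol adduct F2. Dehydration with methyl N-(triethylammoniumsulfonyl)carbamate, which can only eliminate toward C12, gives the 11,12-alkene F3. The hydrogenation of step 15 then saturates both double bonds and returns to the route at 24.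

**Step 18.** The two groups flanking the C7 carbonyl (the alkenyl carbon C8 and the neopentyl-type C6 methylene) may be poorly distinguished by the oxazaborolidine, or the reagent may be mismatched with the substrate, giving poor facial selectivity. The fallback uses substrate control followed by stereospecific inversion. Setting out from 27, reduction with NaBH4 and CeCl3·7H2O gives the allylic alcohols, from which the C7 epimer of 28 F4 is separated. A Mitsunobu reaction with 4-nitrobenzoic acid inverts F4 to the 4-nitrobenzoate of 28 F5, and methanolysis with K2CO3 returns to the route at 28.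

**Step 7.** Discrimination between C2 and C3 may be incomplete, or the enone carbonyl may be ketalised as well. The fallback decides the regiochemistry at an enol ether stage, where the isomers can be separated and recycled by acid. Setting out from 12, methanol and trimethyl orthoformate with TsOH give the conjugated 2-methoxy-1-en-3-one F6. Acid-catalysed exchange of F6 with ethane-1,2-diol then closes the dioxolane and returns to the route at 13.

**Step 24.** Hydrolysis of a ketal next to a carbonyl group is slow, and acid strong enough to open it may add water or trifluoroacetate to the exocyclic enone or cause oligomerisation. The fallback keeps C18 masked as an ammonium group during the acid step. Setting out from 32, the Mannich base 33 is isolated and heated with aqueous HCl in THF, which removes the ketal and the tert-butyl ester and gives the amino diosphenol acid F7. Methylation with iodomethane without added base gives the trimethylammonium iodide F8, and aqueous NaHCO3 eliminates trimethylamine to return to the route at 36.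

## Further compounds

F0 | step 6 | none | none
F1 | step 14 | tert-butyl (R)-3-methyl-5-oxopentanoate | O=CC[C@@H](C)CC(=O)OC(C)(C)C
F2 | step 14 | 11-hydroxy aldol adduct of 16 and F1 (C11 epimers) | C1[C@H](O[Si](C)(C)C(C)(C)C)C2(OCCO2)C[C@@H]3[C@@](C)(C(O)C[C@@H](C)CC(=O)OC(C)(C)C)C(=O)C=C[C@]13C
F3 | step 14 | (E)-11,12-didehydro derivative of 23 | C1[C@H](O[Si](C)(C)C(C)(C)C)C2(OCCO2)C[C@@H]3[C@@](C)(/C=C/[C@@H](C)CC(=O)OC(C)(C)C)C(=O)C=C[C@]13C
F4 | step 18 | C7 epimer of 28 (7-OH trans to H-10) | C1[C@H](O[Si](C)(C)C(C)(C)C)C2(OCCO2)C[C@@H]3[C@@](C)(CC[C@@H](C)CC(=O)OC(C)(C)C)C(=C)[C@H](O)C[C@]13C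
F5 | step 18 | 4-nitrobenzoate of 28 | C1[C@H](O[Si](C)(C)C(C)(C)C)C2(OCCO2)C[C@@H]3[C@@](C)(CC[C@@H](C)CC(=O)OC(C)(C)C)C(=C)[C@@H](OC(=O)c4ccc(cc4)[N+](=O)[O-])C[C@]13C
F6 | step 7 | (4aS,8aS)-3-methoxy-8a-methyl-4a,8a-dihydronaphthalene-2,6(1H,5H)-dione (clerodane 2-methoxy-1,6-diene-3,8-dione) | C1C(=O)C(OC)=C[C@@H]2CC(=O)C=C[C@]12C
F7 | step 24 | 4-(dimethylaminomethyl) diosphenol acid (C4 epimers) | CN(C)CC1C(=O)C(O)=C[C@@H]2[C@@](C)(CC[C@@H](C)CC(=O)O)[C@H](C)[C@@H](OC(C)=O)C[C@]12C
F8 | step 24 | 4-(trimethylammoniomethyl) diosphenol acid iodide | C[N+](C)(C)CC1C(=O)C(O)=C[C@@H]2[C@@](C)(CC[C@@H](C)CC(=O)O)[C@H](C)[C@@H](OC(C)=O)C[C@]12C.[I-]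
A1 | alternative 1 | protected cis-fused 4-methylene-5-methyl decalin-3-one | C=C1C(=O)CC[C@@H]2[C@@](C)(CC[C@@H](C)CC(=O)OC(C)(C)C)[C@H](C)[C@@H](O[Si](C)(C)C(C)(C)C)C[C@]12C
A2 | alternative 1 | protected 19-nor-4-en-3-one (octalone) | O=C1CC[C@@H]2[C@@](C)(CC[C@@H](C)CC(=O)OC(C)(C)C)[C@H](C)[C@@H](O[Si](C)(C)C(C)(C)C)CC2=C1
A3 | alternative 2 | cis-fused C1-keto octalin silyl enol ether with C11 methyl ester | C1CCC(=O)[C@@H]2[C@@](C)(C(=O)OC)[C@H](C)C(O[Si](C)(C)C(C)(C)C)=C[C@]12C
A4 | alternative 2 | methyl 10-(tert-butyldimethylsilyloxy)-2,8-dimethyl-4-oxododeca-2,8,10-trienoate | COC(=O)/C(C)=C/C(=O)CCC/C(C)=C/C(O[Si](C)(C)C(C)(C)C)=C/C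
A5 | alternative 3 | cis-fused decalin with ring A 3-en-2-one | C1=CC(=O)C[C@@H]2[C@@](C)(CC[C@@H](C)CC(=O)OC(C)(C)C)[C@H](C)[C@@H](O[Si](C)(C)C(C)(C)C)C[C@]12C
A6 | alternative 3 | 4-methylcyclohexa-2,5-dienone carrying the C6–C9 tether with a 9(20)-methylene group | C=C(CC[C@@H](C)CC(=O)OC(C)(C)C)[C@H](C)[C@@H](O[Si](C)(C)C(C)(C)C)CC1(C)C=CC(=O)C=C1
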